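**Plan**

1. Retrosynthesis: the three galloyl C(=O)–O bonds and the carboxyl protection are cut first (benzyl quinate), then the C1–CO2H bond (C1 ketone plus a carboxyl carbon from ethyl vinyl ether), then the ring bond C5–C6 of the cyclohexane by retro-aldol.
2. Enabling feature: quinate C5, C4 and C3 (C3–O/C4–O cis, C5–O trans), the methylenes C6 and C2 and the C1 carbonyl correspond atom for atom to C1, C2, C3, the C-methyl, a deoxygenated C4 and an oxidised C5 of L-rhamnose, so an open-chain 1,5-keto aldehyde can close the carbocycle.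
3. Forward: L-rhamnose → benzyl glycoside 2,3-acetonide → C4 deoxygenation → lactol → diol → keto aldehyde 8; the only ring-forming event, the cyclohexane, occurs in step 8 (methyl carbon onto the aldehyde).
4. Silylation, 1-ethoxyvinyllithium addition and ozonolysis then install the carboxyl; hydrolysis gives quinic acid, which is benzylated, esterified with three equivalents of perbenzylated gallic acid and hydrogenolysed.
5. Stereochemistry: C3 and C4 are C3 and C2 of L-rhamnose; C5 is set in the aldol (catalyst and dioxolane acting in the same sense); C1 is set by addition to the ketone on the face opposite the acetonide.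
6. Numbering: sugar numbering up to 8, quinate numbering from 9 on (sugar C1, C2, C3, C4, C5, C6 = quinate C5, C4, C3, C2, C1, C6).

Key step: step 8

Assumption: 3,4,5-tris(benzyloxy)benzoic acid 18 (gallic acid with its three phenols benzylated) is taken as a commercial starting material, and L-rhamnose is used as its monohydrate.

**Route**

Step 1
Reactants: 1 L-rhamnose
Product: 2 benzyl α-L-rhamnopyranoside
Conditions: BnOH, TsOH·H2O (cat.), 80 °C
Reagents that add atoms: benzyl alcohol, OCc1ccccc1
Why: Fischer glycosidation under thermodynamic control gives the pyranoside with the axial (α) benzyloxy group favoured by the anomeric effect, and this anomeric centre is only temporary.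

Step 2
Reactants: 2 benzyl α-L-rhamnopyranoside
Product: 3 benzyl 2,3-O-isopropylidene-α-L-rhamnopyranoside
Conditions: 2,2-dimethoxypropane, TsOH·H2O (cat.), acetone, rt
Reagents that add atoms: 2,2-dimethoxypropane, COC(C)(C)OC
Why: Acid-catalysed transacetalisation (isopropylidene acetal formation) prefers the cis-2,3-diol, which closes an unstrained dioxolane, and leaves O4–H as the only free hydroxyl.

Step 3
Reactants: 3 benzyl 2,3-O-isopropylidene-α-L-rhamnopyranoside
Product: 4 benzyl 4-O-(imidazol-1-ylthiocarbonyl)-2,3-O-isopropylidene-α-L-rhamnopyranoside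
Conditions: 1,1'-thiocarbonyldiimidazole, DMAP (cat.), toluene, 80 °C
Reagents that add atoms: 1,1'-thiocarbonyldiimidazole, S=C(n1ccnc1)n1ccnc1
Why: Thioacylation of the single free secondary hydroxyl provides the thiocarbonyl group needed for radical C–O cleavage.

Step 4
Reactants: 4 benzyl 4-O-(imidazol-1-ylthiocarbonyl)-2,3-O-isopropylidene-α-L-rhamnopyranoside
Product: 5 benzyl 4,6-dideoxy-2,3-O-isopropylidene-α-L-lyxo-hexopyranoside
Conditions: Bu3SnH, AIBN (cat.), toluene, 110 °C
Reagents that add atoms: none
Why: Barton–McCombie deoxygenation, in which the stannyl radical adds to sulfur, the secondary C4 radical is released and takes hydrogen from the stannane, after which C4 is no longer stereogenic.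

Step 5
Reactants: 5 benzyl 4,6-dideoxy-2,3-O-isopropylidene-α-L-lyxo-hexopyranoside
Product: 6 4,6-dideoxy-2,3-O-isopropylidene-L-lyxo-hexopyranose (lactol, anomer mixture)
Conditions: H2 (1 atm), 10% Pd/C, EtOAc, rt
Reagents that add atoms: none
Why: Hydrogenolysis of the benzylic C–O bond frees the anomeric hydroxyl under neutral conditions that keep the acid-labile acetonide, which acid hydrolysis of a glycoside would not.

Step 6
Reactants: 6 4,6-dideoxy-2,3-O-isopropylidene-L-lyxo-hexopyranose
Product: 7 4,6-dideoxy-2,3-O-isopropylidene-L-lyxo-hexitol (sugar numbering kept; 1,5-diol)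
Conditions: NaBH4, EtOH, 0 °C → rt
Reagents that add atoms: none
Why: Borohydride reduction of the open hydroxy-aldehyde tautomer of the lactol gives the 1,5-diol, whose two hydroxyls are exactly the two positions to be oxidised.

Step 7
Reactants: 7 4,6-dideoxy-2,3-O-isopropylidene-L-lyxo-hexitol
Product: 8 (4R,5R)-2,2-dimethyl-5-(2-oxopropyl)-1,3-dioxolane-4-carbaldehyde (the 4,6-dideoxy-2,3-O-isopropylidene-hexos-5-ulose with the C2/C3 configuration of L-rhamnose, aldehydo form)
Conditions: (COCl)2, DMSO, CH2Cl2, −78 °C; then i-Pr2NEt, −78 → −30 °C; used crude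
Reagents that add atoms: none
Why: Swern oxidation, in which both hydroxyls are converted to alkoxysulfonium ions before the base is added, so that aldehyde and ketone are unveiled together without a lactol that would be over-oxidised, while the hindered base and low temperature spare the α-alkoxy aldehyde centre.

Step 8
Reactants: 8 (4R,5R)-2,2-dimethyl-5-(2-oxopropyl)-1,3-dioxolane-4-carbaldehyde
Product: 9 (3R,4S,5R)-3-hydroxy-4,5-(isopropylidenedioxy)cyclohexanone (quinate numbering: C1 ketone, 3,4-O-isopropylidene, 5-OH trans to O4)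
Conditions: D-proline (20 mol %), DMSO, rt
Reagents that add atoms: none
Why: D-Proline condenses with the methyl ketone to its terminal enamine (sugar C5=C6), the enamine carbon adds to the C1 aldehyde while the carboxylic acid protonates the developing alkoxide, and hydrolysis of the iminium ion releases 9 and the catalyst. The closest known reactions are the proline-mediated Hajos–Parrish cyclisation and the aldol closure of 6-deoxyhexos-5-uloses, the dicarbonyl intermediates of the Ferrier carbocyclisation. The cyclohexanone closes in the 6-(enolendo)-exo-trig mode, since both enamine carbons end up in the ring and the aldehyde oxygen outside it. The new carbinol centre (quinate C5, R) is controlled by the dioxolane-bearing chair: the aldehyde oxygen can sit axial and antiperiplanar to the C2–O bond with the C3–O bond equatorial, which leads to the hydroxyl trans to O4, whereas the chair leading to the cis isomer forces the aldehyde oxygen syn-axial to the C3 oxygen; D-proline is chosen because, by analogy with the Hajos–Parrish transition state, its acid group in the anti enamine should lie over that axial oxygen on the required face, and the reversibility of the aldol adds a thermodynamic bias toward the isomer with the equatorial hydroxyl. The step needs regioselectivity between the methyl group and the C4 methylene and must leave the α-alkoxy aldehyde centre alone: only the methyl enamine can reach the aldehyde through a six-membered transition state (the C4 enamine would close a cyclobutane), and the α-branched, α-oxygenated aldehyde is a poor enamine donor and therefore acts only as the acceptor.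

Step 9
Reactants: 9 (3R,4S,5R)-3-hydroxy-4,5-(isopropylidenedioxy)cyclohexanone
Product: 10 (3R,4R,5R)-3-(tert-butyldimethylsilyloxy)-4,5-(isopropylidenedioxy)cyclohexanone
Conditions: TBSCl, imidazole, DMF, rt
Reagents that add atoms: tert-butyldimethylsilyl chloride, CC(C)(C)[Si](C)(C)Cl
Why: Silyl ether formation caps the β-hydroxyl so that the organolithium of the next step meets no alkoxide that could trigger retro-aldol cleavage.

Step 10
Reactants: 10 (3R,4R,5R)-3-(tert-butyldimethylsilyloxy)-4,5-(isopropylidenedioxy)cyclohexanone; 11 ethyl vinyl ether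
Product: 13 5-O-TBS-3,4-O-isopropylidene-1-C-(1-ethoxyvinyl)cyclohexane-1,3,4,5-tetrol (quinate configuration; C1–OH cis to O3/O4), via 1-ethoxyvinyllithium 12 (not isolated)
Conditions: 11, t-BuLi, THF, −78 → 0 °C; then 10, THF, −78 °C; then H2O
Reagents that add atoms: none
Why: α-Lithiation of the vinyl ether gives an alkoxycarbonyl-anion equivalent whose 1,2-addition to the ketone takes the equatorial path on the chair with O3 axial, i.e. the face opposite the acetonide, because the axial path is blocked by the syn-axial C3–O bond, so that the new C1 hydroxyl is axial and cis to O3 and O4.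

Step 11
Reactants: 13 5-O-TBS-3,4-O-isopropylidene-1-C-(1-ethoxyvinyl)cyclohexane-1,3,4,5-tetrol
Product: 14 ethyl 5-O-(tert-butyldimethylsilyl)-3,4-O-isopropylidenequinate
Conditions: O3, CH2Cl2, −78 °C; then Me2S, −78 °C → rt
Reagents that add atoms: ozone, [O-][O+]=O
Why: Ozonolysis of the electron-rich enol ether double bond gives the ethyl ester directly, with formaldehyde as the other fragment, and does not touch the C1 configuration.

Step 12
Reactants: 14 ethyl 5-O-(tert-butyldimethylsilyl)-3,4-O-isopropylidenequinate
Product: 16 (−)-quinic acid, via lithium 5-O-TBS-3,4-O-isopropylidenequinate 15 (not isolated)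
Conditions: LiOH, THF–H2O, rt; then 2 M HCl, 40 °C
Reagents that add atoms: lithium hydroxide, [Li+].[OH-]
Why: Ester saponification followed by acid hydrolysis of the isopropylidene acetal and the silyl ether frees the carboxyl and all four hydroxyls without involving a stereocentre.

Step 13
Reactants: 16 (−)-quinic acid
Product: 17 benzyl quinate
Conditions: BnBr, Cs2CO3, DMF, rt
Reagents that add atoms: benzyl bromide, BrCc1ccccc1
Why: Carboxylate O-alkylation, in which carbonate deprotonates only the carboxylic acid, so that the caesium carboxylate alone is benzylated and the four hydroxyls stay free.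

Step 14
Reactants: 17 benzyl quinate; 18 3,4,5-tris(benzyloxy)benzoic acid (first of the three equivalents that are incorporated)
Product: 19 benzyl 3,4,5-tris-O-[3,4,5-tris(benzyloxy)benzoyl]quinate
Conditions: 18 (3.6 equiv in all), DCC (3.8 equiv), DMAP (0.5 equiv), CH2Cl2–DMF, 0 °C → rt
Reagents that add atoms: 3,4,5-tris(benzyloxy)benzoic acid (second equivalent of 18), O=C(O)c1cc(OCc2ccccc2)c(OCc2ccccc2)c(OCc2ccccc2)c1; 3,4,5-tris(benzyloxy)benzoic acid (third equivalent of 18), OC(=O)c1cc(OCc2ccccc2)c(OCc3ccccc3)c(OCc4ccccc4)c1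
Why: Threefold Steglich esterification, in which three molecules of 18 are activated by DCC and transferred by DMAP to the three secondary hydroxyls, one acyl group each, whereas the tertiary C1 hydroxyl, hindered and deactivated by the geminal ester, is expected to stay free.

Step 15
Reactants: 19 benzyl 3,4,5-tris-O-[3,4,5-tris(benzyloxy)benzoyl]quinate
Product: 20 3,4,5-tri-O-galloylquinic acid
Conditions: H2 (1 atm), 10% Pd/C, THF–MeOH, rt
Reagents that add atoms: none
Why: Catalytic hydrogenolysis removes the nine benzyl ethers and the benzyl ester under conditions to which the aryl ester links and the four stereocentres are inert.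

**Compound list**

1 | L-rhamnose (6-deoxy-L-mannose, monohydrate used) | C[C@H](O)[C@H](O)[C@@H](O)[C@@H](O)C=O | starting material
2 | benzyl α-L-rhamnopyranoside | C[C@H]1[C@H](O)[C@@H](O)[C@@H](O)[C@H](OCc2ccccc2)O1 | intermediate
3 | benzyl 2,3-O-isopropylidene-α-L-rhamnopyranoside | C[C@H]1[C@H](O)[C@H]2OC(C)(C)O[C@H]2[C@H](OCc3ccccc3)O1 | intermediate
4 | benzyl 4-O-(imidazol-1-ylthiocarbonyl)-2,3-O-isopropylidene-α-L-rhamnopyranoside | C[C@H]1[C@H](OC(=S)n2ccnc2)[C@H]3OC(C)(C)O[C@H]3[C@H](OCc4ccccc4)O1 | intermediate
5 | benzyl 4,6-dideoxy-2,3-O-isopropylidene-α-L-lyxo-hexopyranoside | C[C@H]1C[C@H]2OC(C)(C)O[C@H]2[C@H](OCc3ccccc3)O1 | intermediate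
6 | 4,6-dideoxy-2,3-O-isopropylidene-L-lyxo-hexopyranose (anomer mixture) | C[C@H]1C[C@H]2OC(C)(C)O[C@H]2C(O)O1 | intermediate
7 | 4,6-dideoxy-2,3-O-isopropylidene-L-lyxo-hexitol, (2S)-1-[(4R,5S)-5-(hydroxymethyl)-2,2-dimethyl-1,3-dioxolan-4-yl]propan-2-ol | C[C@H](O)C[C@H]1OC(C)(C)O[C@H]1CO | intermediate
8 | (4R,5R)-2,2-dimethyl-5-(2-oxopropyl)-1,3-dioxolane-4-carbaldehyde (cis; 4,6-dideoxy-2,3-O-isopropylidene-hexos-5-ulose) | CC(=O)C[C@H]1OC(C)(C)O[C@H]1C=O | intermediate
9 | (3R,4S,5R)-3-hydroxy-4,5-(isopropylidenedioxy)cyclohexanone | O=C1C[C@@H](O)[C@@H]2OC(C)(C)O[C@@H]2C1 | intermediate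
10 | (3R,4R,5R)-3-(tert-butyldimethylsilyloxy)-4,5-(isopropylidenedioxy)cyclohexanone | O=C1C[C@@H](O[Si](C)(C)C(C)(C)C)[C@@H]2OC(C)(C)O[C@@H]2C1 | intermediate
11 | ethyl vinyl ether | C=COCC | starting material
12 | 1-ethoxyvinyllithium | [Li]C(=C)OCC | intermediate (not isolated)
13 | 5-O-TBS-3,4-O-isopropylidene-1-C-(1-ethoxyvinyl)cyclohexane-1,3,4,5-tetrol (C1–OH cis to O3/O4, ethoxyvinyl cis to O5) | C=C(OCC)[C@@]1(O)C[C@@H](O[Si](C)(C)C(C)(C)C)[C@@H]2OC(C)(C)O[C@@H]2C1 | intermediate
14 | ethyl 5-O-(tert-butyldimethylsilyl)-3,4-O-isopropylidenequinate | CCOC(=O)[C@@]1(O)C[C@@H](O[Si](C)(C)C(C)(C)C)[C@@H]2OC(C)(C)O[C@@H]2C1 | intermediate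
15 | lithium 5-O-(tert-butyldimethylsilyl)-3,4-O-isopropylidenequinate | [Li+].[O-]C(=O)[C@@]1(O)C[C@@H](O[Si](C)(C)C(C)(C)C)[C@@H]2OC(C)(C)O[C@@H]2C1 | intermediate (not isolated)
16 | (−)-quinic acid, (1S,3R,4S,5R)-1,3,4,5-tetrahydroxycyclohexane-1-carboxylic acid | OC(=O)[C@@]1(O)C[C@@H](O)[C@H](O)[C@H](O)C1 | intermediate
17 | benzyl quinate | O=C(OCc1ccccc1)[C@@]2(O)C[C@@H](O)[C@H](O)[C@H](O)C2 | intermediate
18 | 3,4,5-tris(benzyloxy)benzoic acid | OC(=O)c1cc(OCc2ccccc2)c(OCc2ccccc2)c(OCc2ccccc2)c1 | starting material
19 | benzyl 3,4,5-tris-O-[3,4,5-tris(benzyloxy)benzoyl]quinate | O=C(OCc1ccccc1)[C@@]2(O)C[C@@H](OC(=O)c3cc(OCc4ccccc4)c(OCc4ccccc4)c(OCc4ccccc4)c3)[C@H](OC(=O)c3cc(OCc4ccccc4)c(OCc4ccccc4)c(OCc4ccccc4)c3)[C@H](OC(=O)c3cc(OCc4ccccc4)c(OCc4ccccc4)c(OCc4ccccc4)c3)C2 | intermediate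
20 | 3,4,5-tri-O-galloylquinic acid | O=C(O[C@@H]1C[C@](O)(C(=O)O)C[C@@H](OC(=O)c2cc(O)c(O)c(O)c2)[C@H]1OC(=O)c1cc(O)c(O)c(O)c1)c1cc(O)c(O)c(O)c1 | target

**Step count and risks**

Total step count: 15. Longest linear sequence: 15 steps (1 → 20); 11 and 18 enter as purchased.

Steps most likely to fail:

Step 8. The two faces of the aldehyde may not be distinguished well enough, since the match between catalyst and dioxolane is a prediction, so that the hydroxyl ends cis to O4. The fallback sets out from 8 and accepts that outcome: the aldol is run as before, and the cis isomer (3S,4S,5R)-3-hydroxy-4,5-(isopropylidenedioxy)cyclohexanone F1 is treated with MsCl and Et3N in CH2Cl2 at 0 °C. The resulting mesylate F2 is not isolated and eliminates in the same flask to the enone (4S,5R)-4,5-(isopropylidenedioxy)cyclohex-2-en-1-one F3. The C5–C6 bond is thus still made by the aldol, but the carbinol centre is set afterwards. Conjugate borylation (B2pin2, CuCl, NaOt-Bu, Xantphos, MeOH, THF, rt) should occur on the enone face opposite the cis-fused acetonide and give the β-boryl ketone F4 with boron trans to O4. Oxidation with NaBO3·4H2O in THF–H2O proceeds with retention and comes back to the route at 9.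

Step 10. The strongly basic vinyllithium may abstract a proton α to the ketone, after which the β-silyloxy or β-acetal oxygen is lost by E1cB elimination in competition with addition. The fallback sets out from 10 and uses the less basic vinylmagnesium bromide (THF, −78 °C), which should add along the same equatorial path to give the vinyl carbinol F5. Ozonolysis (O3, CH2Cl2, −78 °C; PPh3) gives the α-hydroxy aldehyde F6. Pinnick oxidation (NaClO2, NaH2PO4, 2-methylbut-2-ene, t-BuOH–H2O) gives 5-O-(tert-butyldimethylsilyl)-3,4-O-isopropylidenequinic acid F7, the free acid of 15. F7 is taken through the aqueous HCl stage of step 12 and comes back to the route at 16.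

Step 7. The amine base may epimerise the α-alkoxy aldehyde carbon (sugar C2), or one hydroxyl may be oxidised ahead of the other so that a lactol forms and is over-oxidised. The fallback sets out from 6 and unveils the aldehyde last under neutral conditions. Wittig methylenation of the lactol (Ph3PCH3Br, KOt-Bu, THF) gives the hydroxy alkene (2S)-1-[(4R,5S)-2,2-dimethyl-5-vinyl-1,3-dioxolan-4-yl]propan-2-ol F8. Dess–Martin periodinane (CH2Cl2, NaHCO3) oxidises the secondary alcohol to the methyl ketone 1-[(4R,5S)-2,2-dimethyl-5-vinyl-1,3-dioxolan-4-yl]propan-2-one F9. Ozonolysis (O3, CH2Cl2, −78 °C; PPh3) comes back to the route at 8.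

**Further compounds**

F1 | step 8 | (3S,4S,5R)-3-hydroxy-4,5-(isopropylidenedioxy)cyclohexanone (C5 epimer of 9, quinate numbering) | O=C1C[C@H](O)[C@@H]2OC(C)(C)O[C@@H]2C1
F2 | step 8 | methanesulfonate of F1 (not isolated) | O=C1C[C@H](OS(C)(=O)=O)[C@@H]2OC(C)(C)O[C@@H]2C1
F3 | step 8 | (4S,5R)-4,5-(isopropylidenedioxy)cyclohex-2-en-1-one | O=C1C=C[C@@H]2OC(C)(C)O[C@@H]2C1
F4 | step 8 | 3-(pinacolboryl)-4,5-(isopropylidenedioxy)cyclohexanone, boron trans to O4 | O=C1C[C@@H](B2OC(C)(C)C(C)(C)O2)[C@@H]3OC(C)(C)O[C@@H]3C1
F5 | step 10 | 5-O-TBS-3,4-O-isopropylidene-1-C-vinylcyclohexane-1,3,4,5-tetrol (quinate configuration) | C=C[C@@]1(O)C[C@@H](O[Si](C)(C)C(C)(C)C)[C@@H]2OC(C)(C)O[C@@H]2C1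
F6 | step 10 | 5-O-TBS-3,4-O-isopropylidene-1-hydroxycyclohexane-1-carbaldehyde (quinate configuration) | O=C[C@@]1(O)C[C@@H](O[Si](C)(C)C(C)(C)C)[C@@H]2OC(C)(C)O[C@@H]2C1
F7 | step 10 | 5-O-(tert-butyldimethylsilyl)-3,4-O-isopropylidenequinic acid | OC(=O)[C@@]1(O)C[C@@H](O[Si](C)(C)C(C)(C)C)[C@@H]2OC(C)(C)O[C@@H]2C1
F8 | step 7 | (2S)-1-[(4R,5S)-2,2-dimethyl-5-vinyl-1,3-dioxolan-4-yl]propan-2-ol | C[C@H](O)C[C@H]1OC(C)(C)O[C@H]1C=C
F9 | step 7 | 1-[(4R,5S)-2,2-dimethyl-5-vinyl-1,3-dioxolan-4-yl]propan-2-one | CC(=O)C[C@H]1OC(C)(C)O[C@H]1C=C
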